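## Retrosynthetic overview

1. Target ⇐ its catechol bis(triisopropylsilyl) ether (fluoride).
2. Bicyclo[3.3.1]nonane core ⇐ one acyclic chain (geranylmalonate at C1, aryl β-diketone at C3–C5) by two intramolecular Claisen bonds: C5–C9 closes ring B (C1, C8, C7, C6, C5, C9) first, C2–C3 closes ring A (C1 to C5, C9) second, in the same flask.
3. That chain ⇐ C5–C6 alkylation of an aryl β-diketone dianion with a chiral primary iodide, run in the same flask as the ring closures.
4. Iodide ⇐ Evans acetyl imide + dimethyl isopropylidenemalonate (C7–C8 by Michael addition), then auxiliary-controlled prenylation (C7) and malonate geranylation (C1); β-diketone ⇐ (E)-geranylacetone + silylated methyl 3,4-dihydroxybenzoate.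
5. C7 is the only preset stereocentre; it dictates both bridgeheads during the double ring closure (prenyl equatorial = exo).

Assumption: the target is taken as drawn (C4-enol tautomer, 1S,5S,7R, C7 prenyl exo); core atoms are numbered C1 (bridgehead next to CMe2), C2, C3 (aroyl-bearing), C4, C5 (other bridgehead), C6 (CH2), C7 (CH–prenyl), C8 (CMe2), C9 (bridging C=O); commercial (E)-geranylacetone and (E)-geranyl bromide of high geometric purity are used.

## Route

Step 1
Reactants: 1 (4S)-3-acetyl-4-benzyl-1,3-oxazolidin-2-one; 2 dimethyl 2-(propan-2-ylidene)propanedioate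
Product: 3 dimethyl 2-{4-[(4S)-4-benzyl-2-oxo-1,3-oxazolidin-3-yl]-2-methyl-4-oxobutan-2-yl}propanedioate
Conditions: LiN(SiMe3)2, THF, −78 °C; then 2, −78 → −40 °C
Reagents that add atoms: dimethyl 2-(propan-2-ylidene)propanedioate (2), COC(=O)C(=C(C)C)C(=O)OC
Why: Michael addition of the unhindered lithium acetate-imide enolate to the doubly activated alkylidene malonate is driven by formation of the more stable malonate enolate and builds the C8 gem-dimethyl quaternary carbon next to the future C1; no stereocentre is formed.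

Step 2
Reactants: 3 dimethyl 2-{4-[(4S)-4-benzyl-2-oxo-1,3-oxazolidin-3-yl]-2-methyl-4-oxobutan-2-yl}propanedioate; 4 1-bromo-3-methylbut-2-ene; 5 (2E)-1-bromo-3,7-dimethylocta-2,6-diene
Product: 7 dimethyl 2-[(3S)-3-{[(4S)-4-benzyl-2-oxo-1,3-oxazolidin-3-yl]carbonyl}-2,6-dimethylhept-5-en-2-yl]-2-[(2E)-3,7-dimethylocta-2,6-dien-1-yl]propanedioate, via monoprenylated imide malonate enolate 6 (not isolated)
Conditions: NaN(SiMe3)2 (2.1 equiv), THF, −78 °C; 4 (1.05 equiv), −78 → −45 °C; then 5 (2 equiv), DMPU, −45 °C → rt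
Reagents that add atoms: 1-bromo-3-methylbut-2-ene (4), BrCC=C(C)C; (2E)-1-bromo-3,7-dimethylocta-2,6-diene (5), BrC/C=C(\C)CCC=C(C)C
Why: Evans asymmetric alkylation inside a one-flask sequential dianion dialkylation: the more reactive chelated sodium (Z)-imide enolate is prenylated first on the face opposite the benzyl group, which sets C7 (S here, the R centre of the target), and the sluggish hindered malonate enolate is then geranylated to make C1 quaternary.

Step 3
Reactants: 7 dimethyl 2-[(3S)-3-{[(4S)-4-benzyl-2-oxo-1,3-oxazolidin-3-yl]carbonyl}-2,6-dimethylhept-5-en-2-yl]-2-[(2E)-3,7-dimethylocta-2,6-dien-1-yl]propanedioate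
Product: 8 dimethyl 2-[(2E)-3,7-dimethylocta-2,6-dien-1-yl]-2-[(3S)-3-(hydroxymethyl)-2,6-dimethylhept-5-en-2-yl]propanedioate
Conditions: LiBH4, H2O (1 equiv), Et2O, 0 °C
Reagents that add atoms: none
Why: Reductive cleavage of the Evans imide, in which LiBH4 attacks the activated exocyclic imide carbonyl much faster than the two methyl esters on the congested quaternary carbon, gives the primary alcohol and leaves C7 (no longer α to a carbonyl) and the alkenes untouched.

Step 4
Reactants: 8 dimethyl 2-[(2E)-3,7-dimethylocta-2,6-dien-1-yl]-2-[(3S)-3-(hydroxymethyl)-2,6-dimethylhept-5-en-2-yl]propanedioate; 9 iodine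
Product: 10 dimethyl 2-[(2E)-3,7-dimethylocta-2,6-dien-1-yl]-2-[(3S)-3-(iodomethyl)-2,6-dimethylhept-5-en-2-yl]propanedioate
Conditions: PPh3, imidazole, I2 (premixed), CH2Cl2, 0 °C → rt
Reagents that add atoms: iodine (9), II
Why: Appel iodination (SN2 displacement of the alkoxyphosphonium by iodide) converts the β-branched primary alcohol into the iodide under neutral conditions that spare the trisubstituted alkenes, the esters and C7.

Step 5
Reactants: 11 methyl 3,4-dihydroxybenzoate; 12 chlorotri(propan-2-yl)silane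
Product: 13 methyl 3,4-bis{[tri(propan-2-yl)silyl]oxy}benzoate
Conditions: i-Pr3SiCl, imidazole, DMF, 50 °C
Reagents that add atoms: chlorotri(propan-2-yl)silane (12), CC(C)[Si](Cl)(C(C)C)C(C)C
Why: Imidazole-mediated silyl ether formation masks both acidic phenols as triisopropylsilyl ethers that tolerate amide bases and alkoxides and are later removed by fluoride.

Step 6
Reactants: 13 methyl 3,4-bis{[tri(propan-2-yl)silyl]oxy}benzoate; 14 (5E)-6,10-dimethylundeca-5,9-dien-2-one
Product: 15 (6E)-1-(3,4-bis{[tri(propan-2-yl)silyl]oxy}phenyl)-7,11-dimethyldodeca-6,10-diene-1,3-dione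
Conditions: 14, LiN(SiMe3)2 (2.2 equiv), THF, −78 °C; then 13, −78 °C → rt
Reagents that add atoms: (5E)-6,10-dimethylundeca-5,9-dien-2-one (14), CC(=O)CC/C=C(\C)CCC=C(C)C
Why: Crossed Claisen condensation of the kinetic methyl enolate of the ketone with the non-enolisable aryl ester, driven by deprotonation of the β-diketone product, gives an aryl β-diketone whose only γ-hydrogens sit on the future C5, which already carries its geranyl group.

Step 7
Reactants: 15 (6E)-1-(3,4-bis{[tri(propan-2-yl)silyl]oxy}phenyl)-7,11-dimethyldodeca-6,10-diene-1,3-dione; 10 dimethyl 2-[(2E)-3,7-dimethylocta-2,6-dien-1-yl]-2-[(3S)-3-(iodomethyl)-2,6-dimethylhept-5-en-2-yl]propanedioate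
Product: 17 (1S,5S,7R)-3-(3,4-bis{[tri(propan-2-yl)silyl]oxy}benzoyl)-1,5-bis[(2E)-3,7-dimethylocta-2,6-dien-1-yl]-4-hydroxy-8,8-dimethyl-7-(3-methylbut-2-en-1-yl)bicyclo[3.3.1]non-3-ene-2,9-dione, via acyclic malonate diketone 16 (not isolated)
Conditions: 15 (1.3 equiv), LiN(i-Pr)2 (2.1 equiv per 15), THF, −78 → 0 °C; 10, DMPU, −78 → 0 °C; then LiN(i-Pr)2 (1.5 equiv), −78 °C → 40 °C
Reagents that add atoms: dimethyl 2-[(2E)-3,7-dimethylocta-2,6-dien-1-yl]-2-[(3S)-3-(iodomethyl)-2,6-dimethylhept-5-en-2-yl]propanedioate (10), IC[C@@H](CC=C(C)C)C(C)(C)C(C/C=C(\C)CCC=C(C)C)(C(=O)OC)C(=O)OC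
Why: Proposed new method: the Hauser-type β-diketone dianion is alkylated at its terminal γ-carbon by the primary iodide (C5–C6), a further equivalent of amide base regenerates the dianion at the now tertiary C5, which attacks one of the two diastereotopic malonate esters in a 6-(enolexo)-exo-trig Dieckmann closure (C5–C9, ring B) through a chair that keeps the C7 prenyl group equatorial and places the remaining ester and the acyl chain 1,3-diaxial, the β-diketone enolate carbon C3 then closes ring A on that ester (C2–C3) and deprotonation of the strongly acidic triketone drains the otherwise reversible retro-Claisen manifold towards the exo bicycle, so that the fixed C7 centre sets C1 and C5 as (S); the closest known reaction types are the γ-alkylation and Dieckmann condensation of 1,3-dicarbonyl dianions and the intramolecular Claisen closure of an acyl- and ester-substituted cyclohexanone to a bicyclo[3.3.1]nonane-2,4,9-trione.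

Step 8
Reactants: 17 (1S,5S,7R)-3-(3,4-bis{[tri(propan-2-yl)silyl]oxy}benzoyl)-1,5-bis[(2E)-3,7-dimethylocta-2,6-dien-1-yl]-4-hydroxy-8,8-dimethyl-7-(3-methylbut-2-en-1-yl)bicyclo[3.3.1]non-3-ene-2,9-dione
Product: 18 (1S,5S,7R)-3-(3,4-dihydroxybenzoyl)-1,5-bis[(2E)-3,7-dimethylocta-2,6-dien-1-yl]-4-hydroxy-8,8-dimethyl-7-(3-methylbut-2-en-1-yl)bicyclo[3.3.1]non-3-ene-2,9-dione
Conditions: Bu4NF, AcOH (1:1), THF, 0 °C
Reagents that add atoms: none
Why: Fluoride-mediated desilylation of the two aryl silyl ethers under acetic acid buffering frees the catechol without acid-induced cyclisation of the enol onto the prenyl-type alkenes or base-induced damage to the triketone; no stereocentre is touched.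

## Compound list

1 | (4S)-3-acetyl-4-benzyl-1,3-oxazolidin-2-one | CC(=O)N1[C@@H](Cc2ccccc2)COC1=O | starting material
2 | dimethyl 2-(propan-2-ylidene)propanedioate | COC(=O)C(=C(C)C)C(=O)OC | starting material
3 | dimethyl 2-{4-[(4S)-4-benzyl-2-oxo-1,3-oxazolidin-3-yl]-2-methyl-4-oxobutan-2-yl}propanedioate | O=C(CC(C)(C)C(C(=O)OC)C(=O)OC)N1[C@@H](Cc2ccccc2)COC1=O | intermediate
4 | 1-bromo-3-methylbut-2-ene (prenyl bromide) | BrCC=C(C)C | starting material
5 | (2E)-1-bromo-3,7-dimethylocta-2,6-diene (geranyl bromide) | BrC/C=C(\C)CCC=C(C)C | starting material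
6 | dimethyl 2-[(3S)-3-{[(4S)-4-benzyl-2-oxo-1,3-oxazolidin-3-yl]carbonyl}-2,6-dimethylhept-5-en-2-yl]propanedioate (not isolated; sodium malonate enolate in the flask) | O=C(N1[C@@H](Cc2ccccc2)COC1=O)[C@@H](CC=C(C)C)C(C)(C)C(C(=O)OC)C(=O)OC | intermediate
7 | dimethyl 2-[(3S)-3-{[(4S)-4-benzyl-2-oxo-1,3-oxazolidin-3-yl]carbonyl}-2,6-dimethylhept-5-en-2-yl]-2-[(2E)-3,7-dimethylocta-2,6-dien-1-yl]propanedioate | O=C(N1[C@@H](Cc2ccccc2)COC1=O)[C@@H](CC=C(C)C)C(C)(C)C(C/C=C(\C)CCC=C(C)C)(C(=O)OC)C(=O)OC | intermediate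
8 | dimethyl 2-[(2E)-3,7-dimethylocta-2,6-dien-1-yl]-2-[(3S)-3-(hydroxymethyl)-2,6-dimethylhept-5-en-2-yl]propanedioate | OC[C@@H](CC=C(C)C)C(C)(C)C(C/C=C(\C)CCC=C(C)C)(C(=O)OC)C(=O)OC | intermediate
9 | iodine | II | starting material
10 | dimethyl 2-[(2E)-3,7-dimethylocta-2,6-dien-1-yl]-2-[(3S)-3-(iodomethyl)-2,6-dimethylhept-5-en-2-yl]propanedioate | IC[C@@H](CC=C(C)C)C(C)(C)C(C/C=C(\C)CCC=C(C)C)(C(=O)OC)C(=O)OC | intermediate
11 | methyl 3,4-dihydroxybenzoate | COC(=O)c1ccc(O)c(O)c1 | starting material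
12 | chlorotri(propan-2-yl)silane | CC(C)[Si](Cl)(C(C)C)C(C)C | starting material
13 | methyl 3,4-bis{[tri(propan-2-yl)silyl]oxy}benzoate | COC(=O)c1ccc(O[Si](C(C)C)(C(C)C)C(C)C)c(O[Si](C(C)C)(C(C)C)C(C)C)c1 | intermediate
14 | (5E)-6,10-dimethylundeca-5,9-dien-2-one ((E)-geranylacetone) | CC(=O)CC/C=C(\C)CCC=C(C)C | starting material
15 | (6E)-1-(3,4-bis{[tri(propan-2-yl)silyl]oxy}phenyl)-7,11-dimethyldodeca-6,10-diene-1,3-dione | O=C(CC(=O)CC/C=C(\C)CCC=C(C)C)c1ccc(O[Si](C(C)C)(C(C)C)C(C)C)c(O[Si](C(C)C)(C(C)C)C(C)C)c1 | intermediate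
16 | dimethyl 2-[(2E)-3,7-dimethylocta-2,6-dien-1-yl]-2-[(3R)-3-{(4E)-2-[3-(3,4-bis{[tri(propan-2-yl)silyl]oxy}phenyl)-3-oxopropanoyl]-5,9-dimethyldeca-4,8-dien-1-yl}-2,6-dimethylhept-5-en-2-yl]propanedioate (not isolated; both epimers at the acyl-bearing carbon; lithium enolate in the flask) | O=C(CC(=O)C(C/C=C(\C)CCC=C(C)C)C[C@@H](CC=C(C)C)C(C)(C)C(C/C=C(\C)CCC=C(C)C)(C(=O)OC)C(=O)OC)c1ccc(O[Si](C(C)C)(C(C)C)C(C)C)c(O[Si](C(C)C)(C(C)C)C(C)C)c1 | intermediate
17 | (1S,5S,7R)-3-(3,4-bis{[tri(propan-2-yl)silyl]oxy}benzoyl)-1,5-bis[(2E)-3,7-dimethylocta-2,6-dien-1-yl]-4-hydroxy-8,8-dimethyl-7-(3-methylbut-2-en-1-yl)bicyclo[3.3.1]non-3-ene-2,9-dione | CC(C)=CCC/C(C)=C/C[C@]12C[C@@H](CC=C(C)C)C(C)(C)[C@](C/C=C(\C)CCC=C(C)C)(C(=O)C(C(=O)c3ccc(O[Si](C(C)C)(C(C)C)C(C)C)c(O[Si](C(C)C)(C(C)C)C(C)C)c3)=C1O)C2=O | intermediate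
18 | (1S,5S,7R)-3-(3,4-dihydroxybenzoyl)-1,5-bis[(2E)-3,7-dimethylocta-2,6-dien-1-yl]-4-hydroxy-8,8-dimethyl-7-(3-methylbut-2-en-1-yl)bicyclo[3.3.1]non-3-ene-2,9-dione | CC(C)=CCC/C(C)=C/C[C@]12C[C@@H](CC=C(C)C)C(C)(C)[C@](C/C=C(\C)CCC=C(C)C)(C(=O)C(C(=O)c3ccc(O)c(O)c3)=C1O)C2=O | target

## Step count and risks

Total steps: 8. Longest linear sequence: 6 steps (1 → 2 → 3 → 4 → 7 → 8); steps 5 and 6 form the second branch.

Most likely to fail:

1. Step 7. The β-branched iodide may eliminate or react too slowly with the strongly basic dianion, and the two acylations have to take place at esters on a very congested quaternary carbon. Fallback, setting out from 10 and coming back at 16: alkylate the sodium enolate of allyl 3-oxobutanoate with 10 (NaH, DMF, 50 °C) to the allyl keto ester F1; geranylate its soft enolate with 5 (K2CO3, acetone, reflux) to the quaternary allyl keto ester F2; remove the allyl ester with loss of CO2 (Pd(PPh3)4, morpholine, THF) to the methyl ketone F3; acylate the kinetic methyl enolate of F3 with ester 13 (LiN(SiMe3)2, THF, −78 °C → rt). This gives 16 as an isolated compound, which is then closed to 17 with LiN(i-Pr)2 alone (2.2 equiv, THF, −78 → 40 °C), so both rings are still formed together and the conditions of the closure can be pushed independently of the alkylation.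

2. Step 1. Proton transfer from the γ-methyl groups of 2 to the lithium enolate may outrun C–C bond formation at the β,β-disubstituted acceptor. Fallback, setting out from 2 and coming back at 3: CuI-catalysed conjugate addition of (1,3-dioxolan-2-ylmethyl)magnesium bromide to 2 (THF, −20 °C) gives the acetal malonate F4; aqueous HCl in THF unmasks the aldehyde malonate F5; oxidation with NaClO2/NaH2PO4/2-methylbut-2-ene gives the acid malonate F6; pivaloyl chloride/Et3N followed by (4S)-4-benzyl-1,3-oxazolidin-2-one and LiCl gives 3.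

3. Step 2. The imide enolate sits next to a quaternary carbon and may alkylate sluggishly, and the equally hindered imide 7 may resist clean reductive cleavage in step 3. Fallback, setting out from 2 and coming back at 8 (it replaces steps 1 to 3): condense 5-methylhex-4-enal with (2S)-2-(methoxymethyl)pyrrolidin-1-amine to the chiral hydrazone F7; metalate it with LiN(i-Pr)2 (THF, −78 °C), add the aza-enolate to 2 (asymmetric Michael addition; by analogy with the standard alkylation of such hydrazones this auxiliary should give the required (S) centre, otherwise its enantiomer is used) and trap the malonate enolate in the same flask with 5 (DMPU) to give the hydrazone diester F8; cleave with aqueous oxalic acid to the aldehyde diester F9; reduce with NaBH4 (MeOH, 0 °C) to 8.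

## Further compounds

F1 | step 7 | dimethyl 2-[(2E)-3,7-dimethylocta-2,6-dien-1-yl]-2-[(3R)-2,6-dimethyl-3-{3-oxo-2-[(prop-2-en-1-yloxy)carbonyl]butyl}hept-5-en-2-yl]propanedioate (epimers at the keto-ester carbon) | CC(=O)C(C(=O)OCC=C)C[C@@H](CC=C(C)C)C(C)(C)C(C/C=C(\C)CCC=C(C)C)(C(=O)OC)C(=O)OC
F2 | step 7 | dimethyl 2-[(2E)-3,7-dimethylocta-2,6-dien-1-yl]-2-[(3R)-3-{(4E)-2-acetyl-5,9-dimethyl-2-[(prop-2-en-1-yloxy)carbonyl]deca-4,8-dien-1-yl}-2,6-dimethylhept-5-en-2-yl]propanedioate (epimers at the quaternary keto-ester carbon) | CC(=O)C(C/C=C(\C)CCC=C(C)C)(C(=O)OCC=C)C[C@@H](CC=C(C)C)C(C)(C)C(C/C=C(\C)CCC=C(C)C)(C(=O)OC)C(=O)OC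
F3 | step 7 | dimethyl 2-[(2E)-3,7-dimethylocta-2,6-dien-1-yl]-2-{(3R)-3-[(4E)-2-acetyl-5,9-dimethyldeca-4,8-dien-1-yl]-2,6-dimethylhept-5-en-2-yl}propanedioate (epimers at the acetyl-bearing carbon) | CC(=O)C(C/C=C(\C)CCC=C(C)C)C[C@@H](CC=C(C)C)C(C)(C)C(C/C=C(\C)CCC=C(C)C)(C(=O)OC)C(=O)OC
F4 | step 1 | dimethyl 2-[1-(1,3-dioxolan-2-yl)-2-methylpropan-2-yl]propanedioate | COC(=O)C(C(=O)OC)C(C)(C)CC1OCCO1
F5 | step 1 | dimethyl 2-(2-methyl-4-oxobutan-2-yl)propanedioate | COC(=O)C(C(=O)OC)C(C)(C)CC=O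
F6 | step 1 | 5-methoxy-4-(methoxycarbonyl)-3,3-dimethyl-5-oxopentanoic acid | COC(=O)C(C(=O)OC)C(C)(C)CC(=O)O
F7 | step 2 | (2S)-2-(methoxymethyl)-N-[(1E)-5-methylhex-4-en-1-ylidene]pyrrolidin-1-amine | COC[C@@H]1CCCN1/N=C/CCC=C(C)C
F8 | step 2 | dimethyl 2-[(2E)-3,7-dimethylocta-2,6-dien-1-yl]-2-{(3S)-3-[(E)-{[(2S)-2-(methoxymethyl)pyrrolidin-1-yl]imino}methyl]-2,6-dimethylhept-5-en-2-yl}propanedioate | COC[C@@H]1CCCN1/N=C/[C@@H](CC=C(C)C)C(C)(C)C(C/C=C(\C)CCC=C(C)C)(C(=O)OC)C(=O)OC
F9 | step 2 | dimethyl 2-[(2E)-3,7-dimethylocta-2,6-dien-1-yl]-2-[(3S)-3-formyl-2,6-dimethylhept-5-en-2-yl]propanedioate | O=C[C@@H](CC=C(C)C)C(C)(C)C(C/C=C(\C)CCC=C(C)C)(C(=O)OC)C(=O)OC
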